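**Strategy**

Everything rests on opening the dihydropyranone ring B of the chromanone at C2–C3. C2 is fully substituted (ring oxygen O1, CH3, C3H2 and the exocyclic CH2), so this cut turns it into the O–C–H methine of an aryl ether of (R)-3-hydroxybutanoate, a centre available from the chiral pool. In one operation a dirhodium carbenoid on the ortho acyl carbon inserts into that C–H bond with retention, making C2–C3, ring B and the quaternary stereocentre. The precursor is a tert-butyl (3R)-3-aryloxybutanoate whose arene carries an ortho diazoacetyl group, a triflate on its other side and a para silyl ether; chromone annulation and the two 2-oxopropyl arms come later.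

Key step: step 5

Remark: chroman-4-one numbering is used (O1, C2, C3, C4; ring A benzo, ring B pyranone; chromone atoms primed), anhydrous 2,4,6-trihydroxyacetophenone is assumed, and the C2 descriptor switches between S and R along the route only because CIP priorities of the side chain change.

**Route**

Step 1
Reactants: 1 2,4,6-trihydroxyacetophenone
Product: 2 1-[2,6-dihydroxy-4-(triisopropylsilyloxy)phenyl]ethanone
Conditions: TIPSCl (1.05 equiv), imidazole, DMF, 0 °C to rt
Reagents that add atoms: triisopropylsilyl chloride, CC(C)[Si](Cl)(C(C)C)C(C)C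
Why: Selective O-silylation, since the 4-OH is the most acidic hydroxyl, is not flanked by the acetyl group and is not held in the C=O hydrogen bond, so one equivalent of the bulky chloride should react there first.

Step 2
Reactants: 2 1-[2,6-dihydroxy-4-(triisopropylsilyloxy)phenyl]ethanone; 3 tert-butyl (S)-3-hydroxybutanoate
Product: 4 tert-butyl (3R)-3-[2-acetyl-3-hydroxy-5-(triisopropylsilyloxy)phenoxy]butanoate
Conditions: PPh3, DIAD, THF, 0 °C to rt
Reagents that add atoms: none
Why: Mitsunobu etherification of an acidic phenol, in which the second ortho OH stays hydrogen-bonded to the ketone so that mono-alkylation should prevail, and SN2 displacement of the oxyphosphonium inverts the carbinol carbon from (S) to the (R) ether that later fixes C2.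

Step 3
Reactants: 4 tert-butyl (3R)-3-[2-acetyl-3-hydroxy-5-(triisopropylsilyloxy)phenoxy]butanoate
Product: 5 tert-butyl (3R)-3-[2-acetyl-3-(trifluoromethylsulfonyloxy)-5-(triisopropylsilyloxy)phenoxy]butanoate
Conditions: Tf2O, pyridine, CH2Cl2, −20 to 0 °C
Reagents that add atoms: triflic anhydride, O=S(=O)(OS(=O)(=O)C(F)(F)F)C(F)(F)F
Why: O-Sulfonylation of the remaining chelated phenol installs a cross-coupling handle that offers the later carbenoid no C–H bond.

Step 4
Reactants: 5 tert-butyl (3R)-3-[2-acetyl-3-(trifluoromethylsulfonyloxy)-5-(triisopropylsilyloxy)phenoxy]butanoate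
Product: 7 tert-butyl (3R)-3-[2-(2-diazoacetyl)-3-(trifluoromethylsulfonyloxy)-5-(triisopropylsilyloxy)phenoxy]butanoate, via trifluoroacetyl ketone 6 (not isolated)
Conditions: LiN(SiMe3)2 (1.05 equiv), THF, −78 °C; CF3CO2CH2CF3; aq HCl work-up; then MsN3, Et3N, H2O (1 equiv), MeCN, rt
Reagents that add atoms: methanesulfonyl azide, CS(=O)(=O)N=[N+]=[N-]
Why: Detrifluoroacetylative Regitz diazo transfer, in which the amide base deprotonates the methyl ketone much faster than the hindered, less acidic tert-butyl ester, Claisen trifluoroacetylation activates the methyl group, and azide transfer with loss of the trifluoroacetyl group gives the diazomethyl ketone without touching the ether stereocentre.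

Step 5
Reactants: 7 tert-butyl (3R)-3-[2-(2-diazoacetyl)-3-(trifluoromethylsulfonyloxy)-5-(triisopropylsilyloxy)phenoxy]butanoate
Product: 8 tert-butyl 2-[(2S)-2-methyl-4-oxo-5-(trifluoromethylsulfonyloxy)-7-(triisopropylsilyloxy)-3,4-dihydro-2H-chromen-2-yl]acetate
Conditions: Rh2(OAc)4 (2 mol %), CH2Cl2, 40 °C, slow addition of 7
Reagents that add atoms: none
Why: Rh2(OAc)4 (divalent rhodium) strips N2 from 7, and the electron-poor carbene carbon (future C3) engages the electron-rich methine C–H at the ether carbon (future C2), forming the C–C and C–H bonds in one step through a three-membered C–H–C array as the metal leaves. The closest known reaction type is the dirhodium carboxylate-catalysed C–H insertion of 2-alkoxyaryl diazomethyl ketones next to the ether oxygen, which gives chroman-4-ones, combined with the known retentive insertion of such carbenoids into stereogenic tertiary C–H bonds; here a tertiary ether methine is used so that C2 becomes quaternary. Ring B closes as a six-membered ring by 1,6-C–H insertion that makes the C2–C3 bond. The only new stereocentre, C2, is controlled by the substrate: carbon replaces hydrogen on the same face, so the (R) ether centre fixed in step 2 is carried over unchanged (the descriptor reads S in 8 only because the ester arm now outranks C3). The step needs C–H insertion to win over oxonium ylide formation at O1, carbenoid dimerisation and insertion elsewhere: the aryl ether oxygen is a poor donor because its lone pair is shared with the acylated ring, the methine next to oxygen is the only activated C–H within reach (the triflate has none, the silyl and tert-butyl groups are remote), and slow addition keeps the diazo ketone dilute.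

Step 6
Reactants: 8 tert-butyl 2-[(2S)-2-methyl-4-oxo-5-(trifluoromethylsulfonyloxy)-7-(triisopropylsilyloxy)-3,4-dihydro-2H-chromen-2-yl]acetate
Product: 9 2-[(2S)-2-methyl-4-oxo-5-(trifluoromethylsulfonyloxy)-7-(triisopropylsilyloxy)-3,4-dihydro-2H-chromen-2-yl]acetic acid
Conditions: TFA, CH2Cl2, 0 °C to rt
Reagents that add atoms: none
Why: Acidolysis of the tert-butyl ester (loss of 2-methylpropene through the tert-butyl cation) frees the acid without hydroxide, which would endanger the aryl triflate and the β-aryloxy ketone, while the aryl silyl ether and triflate tolerate TFA.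

Step 7
Reactants: 2 1-[2,6-dihydroxy-4-(triisopropylsilyloxy)phenyl]ethanone
Product: 10 1-[2-hydroxy-4-(triisopropylsilyloxy)-6-(trifluoromethylsulfonyloxy)phenyl]ethanone
Conditions: Tf2O (1.0 equiv), pyridine, CH2Cl2, −40 to 0 °C
Reagents that add atoms: triflic anhydride, O=S(=O)(OS(=O)(=O)C(F)(F)F)C(F)(F)F
Why: Mono-O-triflation, because after the first sulfonylation the remaining OH is strongly hydrogen-bonded to the acetyl group and the ring is deactivated, so one equivalent at low temperature should stop at the monotriflate.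

Step 8
Reactants: 9 2-[(2S)-2-methyl-4-oxo-5-(trifluoromethylsulfonyloxy)-7-(triisopropylsilyloxy)-3,4-dihydro-2H-chromen-2-yl]acetic acid; 10 1-[2-hydroxy-4-(triisopropylsilyloxy)-6-(trifluoromethylsulfonyloxy)phenyl]ethanone
Product: 12 1-[2-hydroxy-4-(triisopropylsilyloxy)-6-(trifluoromethylsulfonyloxy)phenyl]-4-[(2R)-2-methyl-4-oxo-5-(trifluoromethylsulfonyloxy)-7-(triisopropylsilyloxy)-3,4-dihydro-2H-chromen-2-yl]butane-1,3-dione, via acid chloride 11 (not isolated)
Conditions: 9, (COCl)2, DMF (cat.), CH2Cl2, 0 °C to rt, evaporate; 10 (2.2 equiv), LiN(SiMe3)2 (4.4 equiv), THF, −78 °C, then 11; AcOH, −78 °C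
Reagents that add atoms: none
Why: Crossed Claisen C-acylation of a preformed phenoxide–enolate by an acid chloride, set up with exactly two equivalents of base per 10 so that no free amide meets the chromanone, a second equivalent of the dianion takes the acidic diketone proton, and the cold quench limits C3 enolisation that could open ring B.

Step 9
Reactants: 12 1-[2-hydroxy-4-(triisopropylsilyloxy)-6-(trifluoromethylsulfonyloxy)phenyl]-4-[(2R)-2-methyl-4-oxo-5-(trifluoromethylsulfonyloxy)-7-(triisopropylsilyloxy)-3,4-dihydro-2H-chromen-2-yl]butane-1,3-dione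
Product: 13 (2R)-2-methyl-2-{[4-oxo-5-(trifluoromethylsulfonyloxy)-7-(triisopropylsilyloxy)-4H-chromen-2-yl]methyl}-5-(trifluoromethylsulfonyloxy)-7-(triisopropylsilyloxy)-2,3-dihydro-4H-chromen-4-one
Conditions: TFA, CH2Cl2, rt
Reagents that add atoms: none
Why: Acid-catalysed cyclodehydration of the 1-(2-hydroxyaryl)-1,3-diketone (hemiketal formation, then loss of water) should give the 4H-chromen-4-one without involving C2.

Step 10
Reactants: 13 (2R)-2-methyl-2-{[4-oxo-5-(trifluoromethylsulfonyloxy)-7-(triisopropylsilyloxy)-4H-chromen-2-yl]methyl}-5-(trifluoromethylsulfonyloxy)-7-(triisopropylsilyloxy)-2,3-dihydro-4H-chromen-4-one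
Product: 14 (2R)-5-allyl-2-{[5-allyl-4-oxo-7-(triisopropylsilyloxy)-4H-chromen-2-yl]methyl}-2-methyl-7-(triisopropylsilyloxy)-2,3-dihydro-4H-chromen-4-one
Conditions: allylSnBu3 (3 equiv), Pd(PPh3)4 (10 mol %), LiCl, 1,4-dioxane, 95 °C
Reagents that add atoms: allyltributylstannane, C=CC[Sn](CCCC)(CCCC)CCCC
Why: Twofold Stille coupling under neutral conditions (chloride-assisted oxidative addition of each aryl triflate to zerovalent palladium, transmetalation from tin, reductive elimination), with both triflates activated by their ortho carbonyl groups.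

Step 11
Reactants: 14 (2R)-5-allyl-2-{[5-allyl-4-oxo-7-(triisopropylsilyloxy)-4H-chromen-2-yl]methyl}-2-methyl-7-(triisopropylsilyloxy)-2,3-dihydro-4H-chromen-4-one
Product: 15 (2R)-2-methyl-2-{[4-oxo-5-(2-oxopropyl)-7-(triisopropylsilyloxy)-4H-chromen-2-yl]methyl}-5-(2-oxopropyl)-7-(triisopropylsilyloxy)-2,3-dihydro-4H-chromen-4-one
Conditions: PdCl2 (20 mol %), CuCl, O2 (1 atm), DMF/H2O, rt
Reagents that add atoms: water, O
Why: Tsuji–Wacker oxidation, in which Markovnikov hydroxypalladation of each terminal alkene by PdCl2 (divalent palladium) and β-hydride elimination give the methyl ketones while CuCl/O2 reoxidises the palladium under non-basic conditions.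

Step 12
Reactants: 15 (2R)-2-methyl-2-{[4-oxo-5-(2-oxopropyl)-7-(triisopropylsilyloxy)-4H-chromen-2-yl]methyl}-5-(2-oxopropyl)-7-(triisopropylsilyloxy)-2,3-dihydro-4H-chromen-4-one
Product: 16 (2R)-7-hydroxy-2-{[7-hydroxy-4-oxo-5-(2-oxopropyl)-4H-chromen-2-yl]methyl}-2-methyl-5-(2-oxopropyl)-2,3-dihydro-4H-chromen-4-one (CNP0319595.1)
Conditions: HF·pyridine, THF, 0 °C to rt
Reagents that add atoms: none
Why: Fluoride-driven cleavage of both aryl silyl ethers (strong Si–F bond) under weakly acidic conditions avoids phenoxide and enolate chemistry of the aryl acetone and β-aryloxy ketone units.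

**Compound list**

1 | 2,4,6-trihydroxyacetophenone | CC(=O)c1c(O)cc(O)cc1O | starting material
2 | 1-[2,6-dihydroxy-4-(triisopropylsilyloxy)phenyl]ethanone | CC(=O)c1c(O)cc(O[Si](C(C)C)(C(C)C)C(C)C)cc1O | intermediate
3 | tert-butyl (S)-3-hydroxybutanoate | C[C@H](O)CC(=O)OC(C)(C)C | starting material
4 | tert-butyl (3R)-3-[2-acetyl-3-hydroxy-5-(triisopropylsilyloxy)phenoxy]butanoate | C[C@H](CC(=O)OC(C)(C)C)Oc1cc(O[Si](C(C)C)(C(C)C)C(C)C)cc(O)c1C(C)=O | intermediate
5 | tert-butyl (3R)-3-[2-acetyl-3-(trifluoromethylsulfonyloxy)-5-(triisopropylsilyloxy)phenoxy]butanoate | C[C@H](CC(=O)OC(C)(C)C)Oc1cc(O[Si](C(C)C)(C(C)C)C(C)C)cc(OS(=O)(=O)C(F)(F)F)c1C(C)=O | intermediate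
6 | tert-butyl (3R)-3-[2-(4,4,4-trifluoro-3-oxobutanoyl)-3-(trifluoromethylsulfonyloxy)-5-(triisopropylsilyloxy)phenoxy]butanoate | C[C@H](CC(=O)OC(C)(C)C)Oc1cc(O[Si](C(C)C)(C(C)C)C(C)C)cc(OS(=O)(=O)C(F)(F)F)c1C(=O)CC(=O)C(F)(F)F | intermediate (not isolated)
7 | tert-butyl (3R)-3-[2-(2-diazoacetyl)-3-(trifluoromethylsulfonyloxy)-5-(triisopropylsilyloxy)phenoxy]butanoate | C[C@H](CC(=O)OC(C)(C)C)Oc1cc(O[Si](C(C)C)(C(C)C)C(C)C)cc(OS(=O)(=O)C(F)(F)F)c1C(=O)C=[N+]=[N-] | intermediate
8 | tert-butyl 2-[(2S)-2-methyl-4-oxo-5-(trifluoromethylsulfonyloxy)-7-(triisopropylsilyloxy)-3,4-dihydro-2H-chromen-2-yl]acetate | FC(F)(F)S(=O)(=O)Oc1cc(O[Si](C(C)C)(C(C)C)C(C)C)cc2c1C(=O)C[C@@](C)(CC(=O)OC(C)(C)C)O2 | intermediate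
9 | 2-[(2S)-2-methyl-4-oxo-5-(trifluoromethylsulfonyloxy)-7-(triisopropylsilyloxy)-3,4-dihydro-2H-chromen-2-yl]acetic acid | FC(F)(F)S(=O)(=O)Oc1cc(O[Si](C(C)C)(C(C)C)C(C)C)cc2c1C(=O)C[C@@](C)(CC(=O)O)O2 | intermediate
10 | 1-[2-hydroxy-4-(triisopropylsilyloxy)-6-(trifluoromethylsulfonyloxy)phenyl]ethanone | CC(=O)c1c(O)cc(O[Si](C(C)C)(C(C)C)C(C)C)cc1OS(=O)(=O)C(F)(F)F | intermediate
11 | 2-[(2S)-2-methyl-4-oxo-5-(trifluoromethylsulfonyloxy)-7-(triisopropylsilyloxy)-3,4-dihydro-2H-chromen-2-yl]acetyl chloride | FC(F)(F)S(=O)(=O)Oc1cc(O[Si](C(C)C)(C(C)C)C(C)C)cc2c1C(=O)C[C@@](C)(CC(=O)Cl)O2 | intermediate (not isolated)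
12 | 1-[2-hydroxy-4-(triisopropylsilyloxy)-6-(trifluoromethylsulfonyloxy)phenyl]-4-[(2R)-2-methyl-4-oxo-5-(trifluoromethylsulfonyloxy)-7-(triisopropylsilyloxy)-3,4-dihydro-2H-chromen-2-yl]butane-1,3-dione | FC(F)(F)S(=O)(=O)Oc1cc(O[Si](C(C)C)(C(C)C)C(C)C)cc2c1C(=O)C[C@@](C)(CC(=O)CC(=O)c1c(O)cc(O[Si](C(C)C)(C(C)C)C(C)C)cc1OS(=O)(=O)C(F)(F)F)O2 | intermediate
13 | (2R)-2-methyl-2-{[4-oxo-5-(trifluoromethylsulfonyloxy)-7-(triisopropylsilyloxy)-4H-chromen-2-yl]methyl}-5-(trifluoromethylsulfonyloxy)-7-(triisopropylsilyloxy)-2,3-dihydro-4H-chromen-4-one | FC(F)(F)S(=O)(=O)Oc1cc(O[Si](C(C)C)(C(C)C)C(C)C)cc2c1C(=O)C[C@@](C)(Cc1cc(=O)c3c(OS(=O)(=O)C(F)(F)F)cc(O[Si](C(C)C)(C(C)C)C(C)C)cc3o1)O2 | intermediate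
14 | (2R)-5-allyl-2-{[5-allyl-4-oxo-7-(triisopropylsilyloxy)-4H-chromen-2-yl]methyl}-2-methyl-7-(triisopropylsilyloxy)-2,3-dihydro-4H-chromen-4-one | C=CCc1cc(O[Si](C(C)C)(C(C)C)C(C)C)cc2c1C(=O)C[C@@](C)(Cc1cc(=O)c3c(CC=C)cc(O[Si](C(C)C)(C(C)C)C(C)C)cc3o1)O2 | intermediate
15 | (2R)-2-methyl-2-{[4-oxo-5-(2-oxopropyl)-7-(triisopropylsilyloxy)-4H-chromen-2-yl]methyl}-5-(2-oxopropyl)-7-(triisopropylsilyloxy)-2,3-dihydro-4H-chromen-4-one | CC(=O)Cc1cc(O[Si](C(C)C)(C(C)C)C(C)C)cc2c1C(=O)C[C@@](C)(Cc1cc(=O)c3c(CC(C)=O)cc(O[Si](C(C)C)(C(C)C)C(C)C)cc3o1)O2 | intermediate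
16 | (2R)-7-hydroxy-2-{[7-hydroxy-4-oxo-5-(2-oxopropyl)-4H-chromen-2-yl]methyl}-2-methyl-5-(2-oxopropyl)-2,3-dihydro-4H-chromen-4-one | CC(=O)Cc1cc(O)cc2c1C(=O)C[C@@](C)(Cc1cc(=O)c3c(CC(C)=O)cc(O)cc3o1)O2 | target

**Step count and risks**

Total steps: 12. Longest linear sequence: 11 steps (steps 1–6 and 8–12); step 7 is a one-step branch from 2.

Steps most likely to fail:

1. Step 5. The carbenoid may attack the lone pair of the ether oxygen instead of the C–H bond (oxonium ylide, then 1,2-shift or β-elimination of the butanoate chain), may dimerise, or may react in part by stepwise hydride transfer, which would erode the configuration at C2. The fallback sets out from 10 and comes back at 8, building C2 by polar chemistry and resolving. Compound 10 is condensed with N,N-dimethylacetamide dimethyl acetal (toluene, 110 °C, then AcOH) to 2-methyl-5-(trifluoromethylsulfonyloxy)-7-(triisopropylsilyloxy)-4H-chromen-4-one F1. F1 is activated with TBSOTf as its 4-silyloxybenzopyrylium ion and trapped at C2 by 1-tert-butoxy-1-(tert-butyldimethylsilyloxy)ethene (Mukaiyama–Michael addition) to give racemic tert-butyl 2-[4-(tert-butyldimethylsilyloxy)-2-methyl-5-(trifluoromethylsulfonyloxy)-7-(triisopropylsilyloxy)-2H-chromen-2-yl]acetate F2. Mild aqueous acid hydrolyses the silyl enol ether to racemic tert-butyl 2-[2-methyl-4-oxo-5-(trifluoromethylsulfonyloxy)-7-(triisopropylsilyloxy)-3,4-dihydro-2H-chromen-2-yl]acetate F3. Preparative chromatography on a chiral stationary phase then separates 8 from its (2R) enantiomer F4, which is set aside.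

2. Step 8. Proton transfer from C3 of the chromanone or from the acyl donor to the lithium enolate may compete with acylation; the resulting enolate can open ring B by retro-oxa-Michael reaction and reclose with loss of configuration, and O-acylation may compete with C-acylation. The fallback sets out from 10 and comes back at 12 without any base touching the chromanone. Compound 10 is silylated twice with TMSOTf/Et3N (CH2Cl2, 0 °C) to 1-[2-(trimethylsilyloxy)-4-(triisopropylsilyloxy)-6-(trifluoromethylsulfonyloxy)phenyl]-1-(trimethylsilyloxy)ethene F5. This neutral silyl enol ether is C-acylated by acid chloride 11 (prepared from 9 as in step 8) in the presence of ZnCl2 (CH2Cl2/Et2O, rt), a Lewis-acid-mediated acylation of a silyl enol ether. Aqueous work-up removes the trimethylsilyl groups and should give 12.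

3. Step 11. The allyl double bonds may migrate into conjugation with the arenes before oxypalladation, and Markovnikov selectivity may be imperfect at one of the two sites, possibly steered by the ortho carbonyl groups. The fallback sets out from 13 and comes back at 15, replacing hydration by oxidative cleavage. Compound 13 is coupled under the conditions of step 10 with tributyl(2-methylallyl)stannane to (2R)-2-methyl-5-(2-methylallyl)-2-{[5-(2-methylallyl)-4-oxo-7-(triisopropylsilyloxy)-4H-chromen-2-yl]methyl}-7-(triisopropylsilyloxy)-2,3-dihydro-4H-chromen-4-one F6. Its two 1,1-disubstituted alkenes are cleaved by OsO4 (cat.), NaIO4, 2,6-lutidine in dioxane/H2O (Lemieux–Johnson oxidation) to give 15 directly.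

Further compounds
F1 | step 5 | 2-methyl-5-(trifluoromethylsulfonyloxy)-7-(triisopropylsilyloxy)-4H-chromen-4-one | Cc1cc(=O)c2c(OS(=O)(=O)C(F)(F)F)cc(O[Si](C(C)C)(C(C)C)C(C)C)cc2o1
F2 | step 5 | racemic tert-butyl 2-[4-(tert-butyldimethylsilyloxy)-2-methyl-5-(trifluoromethylsulfonyloxy)-7-(triisopropylsilyloxy)-2H-chromen-2-yl]acetate | CC1(CC(=O)OC(C)(C)C)C=C(O[Si](C)(C)C(C)(C)C)c2c(OS(=O)(=O)C(F)(F)F)cc(O[Si](C(C)C)(C(C)C)C(C)C)cc2O1
F3 | step 5 | racemic tert-butyl 2-[2-methyl-4-oxo-5-(trifluoromethylsulfonyloxy)-7-(triisopropylsilyloxy)-3,4-dihydro-2H-chromen-2-yl]acetate | FC(F)(F)S(=O)(=O)Oc1cc(O[Si](C(C)C)(C(C)C)C(C)C)cc2c1C(=O)CC(C)(CC(=O)OC(C)(C)C)O2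
F4 | step 5 | tert-butyl 2-[(2R)-2-methyl-4-oxo-5-(trifluoromethylsulfonyloxy)-7-(triisopropylsilyloxy)-3,4-dihydro-2H-chromen-2-yl]acetate | FC(F)(F)S(=O)(=O)Oc1cc(O[Si](C(C)C)(C(C)C)C(C)C)cc2c1C(=O)C[C@](C)(CC(=O)OC(C)(C)C)O2
F5 | step 8 | 1-[2-(trimethylsilyloxy)-4-(triisopropylsilyloxy)-6-(trifluoromethylsulfonyloxy)phenyl]-1-(trimethylsilyloxy)ethene | C=C(O[Si](C)(C)C)c1c(O[Si](C)(C)C)cc(O[Si](C(C)C)(C(C)C)C(C)C)cc1OS(=O)(=O)C(F)(F)F
F6 | step 11 | (2R)-2-methyl-5-(2-methylallyl)-2-{[5-(2-methylallyl)-4-oxo-7-(triisopropylsilyloxy)-4H-chromen-2-yl]methyl}-7-(triisopropylsilyloxy)-2,3-dihydro-4H-chromen-4-one | C=C(C)Cc1cc(O[Si](C(C)C)(C(C)C)C(C)C)cc2c1C(=O)C[C@@](C)(Cc1cc(=O)c3c(CC(C)=C)cc(O[Si](C(C)C)(C(C)C)C(C)C)cc3o1)O2
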